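At late times the two earlier runs stand still: Friday's X reads 72% of the D charged at 40.0 min, and Tuesday's reads 100% at 40.0 min, with a scatter of 2 percentage points. Friday's J charge is 72.3% of its D charge, which is what its plateau reads, while Tuesday's J exceeds its D. So the two plateaus read as one J making one X.

This gives a quantity to carry to the next flasks. The ceiling is the smaller of one and the J charged over the D charged, counting E together with free X, and below one it marks J as the limiting reagent. For north the ceiling is 53.2%. For east it is 100%, and north-east and west stand at that same value, since their J also exceeds D. Friday's readings are level from 30.0 min, earlier than the new flasks' end, so both chemists below expect the ceilings to be reached.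

| flask | D | J | Z | remark | time |
|---|---|---|---|---|---|
| Friday's | 47 mM | 34 mM | 4 mM | run made earlier |  |
| Tuesday's | 47 mM | 260 mM | 4 mM | run made earlier |  |
| north | 47 mM | 25.0 mM | 4.0 mM |  | 50 min |
| north-east | 47 mM | 50.0 mM | 4.0 mM |  | 50 min |
| west | 47 mM | 100 mM | 4.0 mM |  | 50 min |
| east | 47 mM | 200 mM | 4.0 mM |  | 50 min |

| Friday's: time / min | Friday's: X / % | Tuesday's: time / min | Tuesday's: X / % |
|---|---|---|---|
| 6.00 | 38 | 3.00 | 93 |
| 12.0 | 58 | 5.00 | 102 |
| 20.0 | 68 | 8.00 | 102 |
| 25.0 | 66 | 12.0 | 100 |
| 30.0 | 73 | 20.0 | 98 |
| 40.0 | 72 | 40.0 | 100 |

(standard deviation of a reading: 2 percentage points)

- amounts and yields of X count E too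
- given per volume of solution although it is solid: E
- reactions considered so far: D + Z -> L; G <-> Z + X; E <-> X; J + L -> G
- the concentration of X that is asked is that of its free form alone
- "hardly changes" means that all values lie within two and a half points (for a concentration: within two and a half percent of the largest)

- [X] (only what is free in solution) at the end for north, north-east, west, east, in this order
- how the row runs (rises, then falls / rises all the way / falls all the way / falls, then rises / hardly changes)

Two chemists differ over the dissolved part, which the readings do not show, since they count E with X. The first takes X to stay in solution, so that free X follows the ceiling. The forecast is this chemist's: 25 mM, 47 mM, 47 mM, 47 mM, with the shape "rises all the way", on the stated ground “My expectation assumes no crystals form”.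

The second chemist takes crystallising as fast and reckons with what it leaves in solution. X above the solubility goes into E, so a raised ceiling adds to E and leaves the free part where it was. The readings give no level for that solubility, but one comparison is enough. North has a lower ceiling than east, so if the solubility lies under north's 53.2%, the row stays flat. The second chemist therefore expects a row that hardly changes, at a level left open.

The simulation gives 0.494 mM, 0.496 mM, 0.490 mM, 0.490 mM, with the shape "hardly changes". North's free X is 1.05% of the D charged, and the row is the second chemist's.

    D + Z → L (k = 9.50 /M/s)
    G ⇌ Z + X (K = 0.120 M, k = 0.660 /s)
    E ⇌ X, rate k3*(cs3 - [X]) while solid is left; crystals form when [X] > cs3 (solubility = 0.490 mM, k = 0.0240 /s)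
    J + L → G (k = 0.540 /M/s)

North's ceiling of 53.2% is met by X at 53.1% at 50.0 min, and east's ceiling of 100% by X at >99.9%, yet E makes up 52.1% and 98.9% of the D charged in these two flasks, the saturation of X keeping the free part level. The first chemist's view has its region where the ceiling lies under the solubility, 1.04% of the D charged, so that no crystals form. With saturation taken away, north's free X goes from 1.05% to 53.1% of the D charged, and east's from 1.04% to 97.6%.

The data stem from a simulated flask for substances that don't exist, noise included.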